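**Remark (assumption):** enantiopure (R)-3-methyloxolan-2-one is taken as purchasable. Atoms carry the germacrane numbers of the target: C1 ketone, C2/C3 methylenes, C4 (methyl C15), C5 (isovalerate), C6 (OH), C7/C8 lactone fusion, C9 (isobutyrate), C10 (OH, methyl C14), C11–C13 lactone carbons.

## Retrosynthetic overview

1. Target 30 comes from late acylations (O9 isobutyrate, O5 isovalerate) of a 5,6-diol made by osmylation of an (E)-C5=C6 cyclodecenone; the 8,12-lactone is closed by oxidation of a C8/C12 diol while C6 is still an alkene carbon.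
2. The ten-membered ring is not cyclised directly. The C1 ketone and the C6 carbinol sit 1,6 across the ring, with the C5 oxygen next to C6, so the transannular C1–C6 bond is a retro-Grob bond. Samarium Barbier closure of six-membered ring A (C1–C6) through the C1–C2 bond, then Grob cleavage of C1–C6 in the same flask, expands a cyclohexanone by four carbons.
3. That cyclohexanone, ring B (C1, C10, C9, C8, C7, C6), is the intact ring of (R)-carvone: its methyl is C14 on C10, its isopropenyl is C11–C13 on C7, and its C1–C6 bond is the one later cut. O8, O9, O10 and the C1 carbonyl are set on the six-membered ring.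
4. C2–C5 and C15 come from (R)-3-methyloxolan-2-one as (R)-4-iodo-2-methylbutanal, joined at C6 by a syn-selective aldol whose carbinol becomes the Grob nucleofuge.
5. Ring order: ring B (chiral pool), ring A (transient, step 14), ten-membered ring (step 14), α-methylene lactone (step 16).

Key step: step 14

## Route

Step 1
Reactants: 1 (R)-(−)-carvone
Product: 2 (R)-10-hydroxycarvone [(5R)-5-(3-hydroxyprop-1-en-2-yl)-2-methylcyclohex-2-en-1-one]
Conditions: SeO2 (0.3 equiv), t-BuOOH, CH2Cl2, rt
Reagents that add atoms: selenium dioxide O=[Se]=O (catalytic oxygen carrier); tert-butyl hydroperoxide CC(C)(C)OO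
Why: Selenium dioxide allylic oxidation (ene reaction, then [2,3]-sigmatropic shift) should hydroxylate the methyl of the 1,1-disubstituted isopropenyl alkene and leave the deactivated enone alone, giving the future C12 oxygen without touching C7.

Step 2
Reactants: 2 (R)-10-hydroxycarvone
Product: 4 (5S,6S)-6-hydroxy-5-(3-hydroxyprop-1-en-2-yl)-2-methylcyclohex-2-en-1-one, via dilithium alkoxide dienolate 3 (not isolated)
Conditions: LDA (LiN(i-Pr)2, 2.2 equiv), THF, −78 °C; then 2-(phenylsulfonyl)-3-phenyloxaziridine, −78 °C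
Reagents that add atoms: 2-(phenylsulfonyl)-3-phenyloxaziridine O=S(=O)(c1ccccc1)N1OC1c1ccccc1
Why: Kinetic deprotonation at the α'-methylene gives the cross-conjugated dienolate, and its hydroxylation by the N-sulfonyloxaziridine (enolate oxidation) should occur anti to the adjacent C7 side chain, setting the C8 oxygen trans to it.

Step 3
Reactants: 4 the diol
Product: 5 bis(tert-butyldimethylsilyl) ether of 4 (silyl on O8 and O12)
Conditions: TBSCl, imidazole, DMF, rt
Reagents that add atoms: tert-butyldimethylsilyl chloride CC(C)(C)[Si](C)(C)Cl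
Why: Standard silylation of the secondary and the primary allylic hydroxyl should mask O8 and O12 for the organometallic steps; no stereocentre is affected.

Step 4
Reactants: 5 the bis-silyl enone
Product: 6 allylic alcohol (C9 hydroxyl cis to the C7 side chain, trans to the C8 silyloxy group; C10=C1 alkene)
Conditions: NaBH4, CeCl3·7H2O, MeOH, −78 °C
Reagents that add atoms: none
Why: Luche 1,2-reduction by axial hydride delivery should give the pseudo-equatorial allylic alcohol, cis to the C7 side chain and trans to O8, which sets C9.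

Step 5
Reactants: 6 the allylic alcohol
Product: 7 epoxy alcohol (1,10-epoxide cis to the C9 hydroxyl)
Conditions: VO(acac)2 (cat.), t-BuOOH, CH2Cl2, 0 °C to rt
Reagents that add atoms: tert-butyl hydroperoxide CC(C)(C)OO
Why: Hydroxyl-directed vanadium-catalysed epoxidation should deliver oxygen to the C10=C1 alkene on the face of the C9 hydroxyl, fixing the C10–O bond cis to O9, while the side-chain alkene has no free hydroxyl nearby and is left alone.

Step 6
Reactants: 7 the epoxy alcohol
Product: 8 C1 benzoate 9,10-diol (O1 trans to O10; O9 and O10 cis)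
Conditions: Ti(OiPr)4, PhCO2H, CH2Cl2, rt
Reagents that add atoms: benzoic acid O=C(O)c1ccccc1
Why: Titanium-assisted opening of the 2,3-epoxy alcohol by benzoate should occur at the distal secondary carbon C1 with inversion (also the trans-diaxial Fürst–Plattner mode), so the tertiary C10–O bond keeps its configuration and the inverted C1 centre is the one later oxidised away.

Step 7
Reactants: 8 the benzoate diol
Product: 9 9,10-O-isopropylidene C1 benzoate
Conditions: 2,2-dimethoxypropane, PPTS (cat.), CH2Cl2, rt
Reagents that add atoms: 2,2-dimethoxypropane COC(C)(C)OC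
Why: Only the cis-vicinal C9/C10 diol can bridge, so acid-catalysed transketalisation should give the dioxolane and present the C10 oxygen as an ether rather than an ester for the samarium step.

Step 8
Reactants: 9 the acetonide benzoate
Product: 10 9,10-O-isopropylidene C1 alcohol
Conditions: K2CO3 (cat.), MeOH, rt
Reagents that add atoms: none
Why: Base-catalysed transesterification with methanol should remove the benzoate without touching the silyl ethers or the acetonide.

Step 9
Reactants: 10 the C1 alcohol
Product: 11 ring B ketone (C1 ketone, C10 methyl/acetonide O, C9 acetonide O, C8 OTBS, C7 side chain C(=CH2)CH2OTBS, C6 methylene)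
Conditions: Dess–Martin periodinane, CH2Cl2, rt
Reagents that add atoms: none
Why: Dess–Martin oxidation of the secondary alcohol should give the ketone, which cannot epimerise because C10 is quaternary and C6 is a methylene.

Step 10
Reactants: 12 (R)-3-methyloxolan-2-one
Product: 14 methyl (R)-4-iodo-2-methylbutanoate, via silyl ester 13 (not isolated)
Conditions: TMSI, CH2Cl2, rt; then MeOH
Reagents that add atoms: iodotrimethylsilane C[Si](C)(C)I; methanol CO
Why: Iodotrimethylsilane should cleave the lactone by SN2 attack of iodide at the O–CH2 carbon and methanolysis of the silyl ester should give the iodo ester, the C4 stereocentre not being involved.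

Step 11
Reactants: 14 the iodo ester
Product: 15 (R)-4-iodo-2-methylbutanal
Conditions: i-Bu2AlH, CH2Cl2, −78 °C
Reagents that add atoms: none
Why: Partial reduction through the tetrahedral aluminium hemiacetal, stable at −78 °C, should give the α-methyl aldehyde, which is used at once to avoid epimerisation at C4.

Step 12
Reactants: 11 ring B ketone; 15 (R)-4-iodo-2-methylbutanal
Product: 18 5,6-syn aldol (C6 side chain trans to the C7 substituent; C5 hydroxyl; C4 methyl; C2 iodide), via lithium enolate 16 (not isolated), via titanium enolate 17 (not isolated)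
Conditions: LDA, THF, −78 °C; ClTi(OiPr)3, −78 to −40 °C; then 15, −78 °C
Reagents that add atoms: none
Why: C6 is the only enolisable position of 11, and the tris(isopropoxy)titanium enolate of a cyclic ketone (a syn-selective aldol donor) should add to 15 anti to the C7 side chain and with 5,6-syn topology, which for the (R)-aldehyde is the 4,5-anti (anti-Felkin) sense normally favoured in syn-selective additions to α-methyl aldehydes through avoidance of a syn-pentane contact.

Step 13
Reactants: 18 the syn aldol
Product: 19 C5 mesylate of 18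
Conditions: Ms2O, pyridine, DMAP (cat.), CH2Cl2, 0 °C
Reagents that add atoms: methanesulfonic anhydride CS(=O)(=O)OS(C)(=O)=O
Why: Sulfonylation under weakly basic conditions at 0 °C should convert the hindered β-hydroxyl into the nucleofuge without E1cB loss and with retention at C5.

Step 14
Reactants: 19 the iodo keto mesylate
Product: 22 (E)-cyclodec-5-enone (C1 ketone, E-C5=C6, C4 methyl, 9,10-acetonide, C8 OTBS, C7 side chain), via alkylsamarium diiodide 20 (not isolated), via bicyclic samarium alkoxide 21 (not isolated)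
Conditions: SmI2 (2.5 equiv), Fe(dbm)3 [tris(dibenzoylmethanato)iron] (2 mol %), THF, −78 °C to rt
Reagents that add atoms: none
Why: Iron-catalysed electron transfer from divalent samarium should reduce the primary C2 iodide to the alkylsamarium 20, which adds to the C1 ketone (Barbier reaction) and closes six-membered ring A as the trivalent samarium alkoxide 21; this alkoxide then undergoes Grob fragmentation, the C1–C6 ring-fusion bond breaking as the C1=O and C5=C6 π bonds form and mesylate leaves C5, so the bicyclo[4.4.0] skeleton opens to the ten-membered ring. The closest known reaction type is the samarium diiodide-mediated sequential Barbier cyclisation/Grob fragmentation of iodoalkyl keto mesylates to medium-ring cycloalkenones, and the second half is the classical Wharton fragmentation of decalin 1,3-diol monosulfonates. Ring A is closed by 6-exo-trig addition of C2 to the C1 carbonyl, and the ten-membered ring arises by four-carbon ring expansion, never by a direct medium-ring cyclisation. No stereocentre is created in 22 (the C1 carbinol is transient), but the E geometry of C5=C6 is set stereospecifically by the 5,6-syn relationship of 19: with the C5–O bond antiperiplanar to C1–C6 (equatorial mesylate on chair ring A), C4 and C7 are anti, whether ring A is cis- or trans-fused. The step needs iodide reduction and carbonyl addition to outrun ketyl formation with loss of the α-oxygen at C10 and E1cB loss of the mesylate; an ether-type (acetonide) α-oxygen, the absence of HMPA and proton sources, low temperature and the fast six-membered closure should secure this. Fragmentation regiochemistry is fixed because C5 carries the only nucleofuge 1,3 to the alkoxide.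

Step 15
Reactants: 22 the bis-silyl cyclodecenone
Product: 23 C8/C12 diol
Conditions: Bu4NF, AcOH, THF, 0 °C to rt
Reagents that add atoms: none
Why: Buffered fluoride should cleave both silyl ethers and release the C8 and C12 hydroxyls with no stereocentre touched.

Step 16
Reactants: 23 the diol
Product: 26 α-methylene-8,12-lactone (9,10-acetonide, E-C5=C6, C1 ketone), via enal 24 (not isolated), via lactol 25 (not isolated)
Conditions: TEMPO (cat.), PhI(OAc)2, CH2Cl2, rt
Reagents that add atoms: none
Why: Nitroxyl-catalysed oxidation should take the primary allylic alcohol to the enal, which is trapped as the lactol by O8 (the only γ-hydroxyl, C6 still being an alkene carbon) and oxidised on to the α-methylene-γ-lactone, so the 8,12-regiochemistry is unambiguous.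

Step 17
Reactants: 26 the acetonide lactone
Product: 27 9,10-diol lactone
Conditions: TFA–H2O (9:1), CH2Cl2, 0 °C
Reagents that add atoms: none
Why: Aqueous acid hydrolysis of the dioxolane should free the C9 and C10 hydroxyls, and the C1 carbonyl, deactivated by its α-oxygen, should resist transannular Prins-type attack by the alkene at 0 °C.

Step 18
Reactants: 27 the 9,10-diol
Product: 28 C9 isobutyrate (C10 hydroxyl free)
Conditions: (i-PrCO)2O, DMAP (cat.), pyridine, CH2Cl2, 0 °C
Reagents that add atoms: isobutyric anhydride CC(C)C(=O)OC(=O)C(C)C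
Why: Acylation under nucleophilic catalysis should take place at C9, the only secondary hydroxyl, the tertiary C10 hydroxyl being inert under these conditions.

Step 19
Reactants: 28 the C9 isobutyrate
Product: 29 (5R,6R)-5,6-diol
Conditions: OsO4 (cat.), (DHQD)2PHAL (cat.), NMO, acetone–H2O, 0 °C
Reagents that add atoms: osmium tetroxide O=[Os](=O)(=O)=O (catalytic oxygen carrier); N-methylmorpholine N-oxide C[N+]1([O-])CCOCC1; water O
Why: Syn-dihydroxylation of the strained (E)-cycloalkene, far more electron-rich than the acrylate-type exocyclic alkene, should occur on its outer face, which in the folded conformer inherited from the fragmentation (C1 carbonyl across the inner face) is the face from which the mesylate left, so O5 returns with the configuration of the aldol carbinol and O6 enters opposite the former C1–C6 bond to give (5R,6R), the facial sense also preferred by the dihydroquinidine-derived ligand.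

Step 20
Reactants: 29 the 5,6-diol
Product: 30 target, (4R,5R,6R,7R,8S,9R,10R)-6,10-dihydroxy-9-isobutyryloxy-5-isovaleryloxy-1-oxogermacr-11(13)-en-8,12-olide
Conditions: (i-BuCO)2O (1.05 equiv), DMAP (cat.), 2,4,6-collidine, CH2Cl2, −40 °C
Reagents that add atoms: isovaleric anhydride CC(C)CC(=O)OC(=O)CC(C)C
Why: Acylation at low temperature with a small excess of anhydride should select the C5 hydroxyl, whose neighbour C4 carries only a methyl group, over the C6 hydroxyl flanked by the lactone ring-fusion carbon C7, and the tertiary C10 hydroxyl does not react.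

## Compound list

1 | (R)-(−)-carvone | CC1=CC[C@H](CC1=O)C(=C)C | starting material
2 | (R)-10-hydroxycarvone | C1[C@H](C(=C)CO)CC=C(C)C1=O | intermediate
3 | dilithium alkoxide dienolate of 2 (not isolated) | [Li]OC1=C[C@H](C(=C)CO[Li])CC=C1C | intermediate
4 | (5S,6S)-6-hydroxy-5-(3-hydroxyprop-1-en-2-yl)-2-methylcyclohex-2-en-1-one | O[C@H]1[C@H](C(=C)CO)CC=C(C)C1=O | intermediate
5 | bis-TBS ether of 4 | CC(C)(C)[Si](C)(C)O[C@H]1[C@H](C(=C)CO[Si](C)(C)C(C)(C)C)CC=C(C)C1=O | intermediate
6 | allylic alcohol (C9 OH cis to C7 side chain, trans to O8) | CC(C)(C)[Si](C)(C)O[C@H]1[C@H](C(=C)CO[Si](C)(C)C(C)(C)C)CC=C(C)[C@@H]1O | intermediate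
7 | 1,10-epoxy-9-ol (epoxide cis to C9 OH) | CC(C)(C)[Si](C)(C)O[C@H]1[C@H](C(=C)CO[Si](C)(C)C(C)(C)C)C[C@@H]2O[C@]2(C)[C@@H]1O | intermediate
8 | C1 benzoate 9,10-diol | CC(C)(C)[Si](C)(C)O[C@H]1[C@H](C(=C)CO[Si](C)(C)C(C)(C)C)C[C@@H](OC(=O)c2ccccc2)[C@](C)(O)[C@@H]1O | intermediate
9 | 9,10-acetonide C1 benzoate | CC(C)(C)[Si](C)(C)O[C@H]1[C@H](C(=C)CO[Si](C)(C)C(C)(C)C)C[C@@H](OC(=O)c3ccccc3)[C@](C)(OC(C)(C)O2)[C@@H]12 | intermediate
10 | 9,10-acetonide C1 alcohol | CC(C)(C)[Si](C)(C)O[C@H]1[C@H](C(=C)CO[Si](C)(C)C(C)(C)C)C[C@@H](O)[C@](C)(OC(C)(C)O2)[C@@H]12 | intermediate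
11 | ring B ketone | CC(C)(C)[Si](C)(C)O[C@H]1[C@H](C(=C)CO[Si](C)(C)C(C)(C)C)CC(=O)[C@](C)(OC(C)(C)O2)[C@@H]12 | intermediate
12 | (R)-3-methyloxolan-2-one | O=C1[C@H](C)CCO1 | starting material
13 | trimethylsilyl (R)-4-iodo-2-methylbutanoate (not isolated) | C[Si](C)(C)OC(=O)[C@H](C)CCI | intermediate
14 | methyl (R)-4-iodo-2-methylbutanoate | COC(=O)[C@H](C)CCI | intermediate
15 | (R)-4-iodo-2-methylbutanal | O=C[C@H](C)CCI | intermediate
16 | lithium enolate of 11 (C1=C6, not isolated) | CC(C)(C)[Si](C)(C)O[C@H]1[C@H](C(=C)CO[Si](C)(C)C(C)(C)C)C=C(O[Li])[C@](C)(OC(C)(C)O2)[C@@H]12 | intermediate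
17 | tris(isopropoxy)titanium enolate of 11 (not isolated) | CC(C)(C)[Si](C)(C)O[C@H]1[C@H](C(=C)CO[Si](C)(C)C(C)(C)C)C=C(O[Ti](OC(C)C)(OC(C)C)OC(C)C)[C@](C)(OC(C)(C)O2)[C@@H]12 | intermediate
18 | 5,6-syn aldol | CC(C)(C)[Si](C)(C)O[C@H]1[C@H](C(=C)CO[Si](C)(C)C(C)(C)C)[C@@H]([C@H](O)[C@H](C)CCI)C(=O)[C@](C)(OC(C)(C)O2)[C@@H]12 | intermediate
19 | C5 mesylate of 18 | CC(C)(C)[Si](C)(C)O[C@H]1[C@H](C(=C)CO[Si](C)(C)C(C)(C)C)[C@@H]([C@H](OS(C)(=O)=O)[C@H](C)CCI)C(=O)[C@](C)(OC(C)(C)O2)[C@@H]12 | intermediate
20 | C2 alkylsamarium diiodide (not isolated) | CC(C)(C)[Si](C)(C)O[C@H]1[C@H](C(=C)CO[Si](C)(C)C(C)(C)C)[C@@H]([C@H](OS(C)(=O)=O)[C@H](C)CC[Sm](I)I)C(=O)[C@](C)(OC(C)(C)O2)[C@@H]12 | intermediate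
21 | bicyclic samarium alkoxide (rings A and B; drawn trans-fused; not isolated) | CC(C)(C)[Si](C)(C)O[C@H]1[C@H](C(=C)CO[Si](C)(C)C(C)(C)C)[C@H]3[C@H](OS(C)(=O)=O)[C@H](C)CC[C@]3(O[Sm](I)I)[C@](C)(OC(C)(C)O2)[C@@H]12 | intermediate
22 | (E)-cyclodec-5-enone | CC(C)(C)[Si](C)(C)O[C@H]1[C@H](C(=C)CO[Si](C)(C)C(C)(C)C)/C=C/[C@H](C)CCC(=O)[C@](C)(OC(C)(C)O2)[C@@H]12 | intermediate
23 | C8/C12 diol | O[C@H]1[C@H](C(=C)CO)/C=C/[C@H](C)CCC(=O)[C@](C)(OC(C)(C)O2)[C@@H]12 | intermediate
24 | C12 enal (not isolated) | O[C@H]1[C@H](C(=C)C=O)/C=C/[C@H](C)CCC(=O)[C@](C)(OC(C)(C)O2)[C@@H]12 | intermediate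
25 | 8,12-lactol (not isolated) | C=C1C(O)O[C@H]2[C@H]1/C=C/[C@H](C)CCC(=O)[C@](C)(OC(C)(C)O3)[C@@H]23 | intermediate
26 | α-methylene-8,12-lactone acetonide | C=C1C(=O)O[C@H]2[C@H]1/C=C/[C@H](C)CCC(=O)[C@](C)(OC(C)(C)O3)[C@@H]23 | intermediate
27 | 9,10-diol lactone | C=C1C(=O)O[C@H]2[C@H]1/C=C/[C@H](C)CCC(=O)[C@](C)(O)[C@@H]2O | intermediate
28 | C9 isobutyrate | C=C1C(=O)O[C@H]2[C@H]1/C=C/[C@H](C)CCC(=O)[C@](C)(O)[C@@H]2OC(=O)C(C)C | intermediate
29 | (5R,6R)-5,6-diol | C=C1C(=O)O[C@H]2[C@H]1[C@@H](O)[C@H](O)[C@H](C)CCC(=O)[C@](C)(O)[C@@H]2OC(=O)C(C)C | intermediate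
30 | target CNP0203887.1 | C=C1C(=O)O[C@H]2[C@H]1[C@@H](O)[C@H](OC(=O)CC(C)C)[C@H](C)CCC(=O)[C@](C)(O)[C@@H]2OC(=O)C(C)C | target

## Count and risks

Total step count: 20. Longest linear sequence: 18 steps (steps 1–9 and 12–20, from carvone); steps 10–11 form the side branch.

**Step 14 (key step).** The cascade may be diverted by reductive loss of the C10 oxygen through the ketyl, by elimination of the β-mesylate before ring closure, or by simple reduction of the iodide. The fallback separates the two events and sets out from aldol 18: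
- The C5 hydroxyl is silylated (TESOTf, 2,6-lutidine) to the triethylsilyl ether F1.
- Ring A is closed by iodine–lithium exchange and addition of the alkyllithium to the C1 ketone (t-BuLi, Et2O–pentane, −100 °C), giving the decalinol F2.
- The triethylsilyl group is removed selectively (HF·pyridine, THF–pyridine, 0 °C) to give the decalin diol F3.
- The secondary hydroxyl is mesylated (MsCl, pyridine) to the hydroxy mesylate F4.
- KOt-Bu in THF effects the Wharton fragmentation and returns the route to 22.

**Step 12 (aldol).** Simple diastereoselection may be poor, since the chair transition state of the cyclic enolate gives the 5,6-anti adduct, and retro-aldol equilibration may occur. The fallback corrects C5 by oxidation and chelation-controlled reduction, setting out from 11 and 15: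
- The lithium enolate aldol, run without control at C5, gives 18 together with the C5-epimeric aldol F5.
- The mixture is oxidised (Dess–Martin periodinane) to the 2-acylcyclohexanone F6.
- Zn(BH4)2 in Et2O at −20 °C delivers hydride to the zinc-chelated 1,3-dicarbonyl anti to the ring residue on C6 and should reduce the less hindered side-chain carbonyl, returning the route to the 5,6-syn aldol 18.

**Step 20 (C5 acylation).** Acylation may take place at the C6 hydroxyl or at both secondary hydroxyls. If the C6 hydroxyl proves the more reactive one, that preference is used for temporary protection, setting out from 29: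
- Silylation (TESOTf, 2,6-lutidine, −78 °C) gives the 6-O-triethylsilyl ether F7.
- The remaining C5 hydroxyl is isovalerylated (isovaleric anhydride, DMAP, rt) to the silylated ester F8.
- HF·pyridine removes the silyl group and returns the route to 30.

Further compounds
F1 | step 14 | C5 triethylsilyl ether of 18 | CC(C)(C)[Si](C)(C)O[C@H]1[C@H](C(=C)CO[Si](C)(C)C(C)(C)C)[C@@H]([C@H](O[Si](CC)(CC)CC)[C@H](C)CCI)C(=O)[C@](C)(OC(C)(C)O2)[C@@H]12
F2 | step 14 | decalinol with C5 triethylsilyl ether (rings A and B, tertiary C1 hydroxyl) | CC(C)(C)[Si](C)(C)O[C@H]1[C@H](C(=C)CO[Si](C)(C)C(C)(C)C)[C@H]3[C@H](O[Si](CC)(CC)CC)[C@H](C)CC[C@]3(O)[C@](C)(OC(C)(C)O2)[C@@H]12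
F3 | step 14 | decalin 1,5-diol | CC(C)(C)[Si](C)(C)O[C@H]1[C@H](C(=C)CO[Si](C)(C)C(C)(C)C)[C@H]3[C@H](O)[C@H](C)CC[C@]3(O)[C@](C)(OC(C)(C)O2)[C@@H]12
F4 | step 14 | decalinol C5 mesylate | CC(C)(C)[Si](C)(C)O[C@H]1[C@H](C(=C)CO[Si](C)(C)C(C)(C)C)[C@H]3[C@H](OS(C)(=O)=O)[C@H](C)CC[C@]3(O)[C@](C)(OC(C)(C)O2)[C@@H]12
F5 | step 12 | C5 epimer of aldol 18 (5,6-anti) | CC(C)(C)[Si](C)(C)O[C@H]1[C@H](C(=C)CO[Si](C)(C)C(C)(C)C)[C@@H]([C@@H](O)[C@H](C)CCI)C(=O)[C@](C)(OC(C)(C)O2)[C@@H]12
F6 | step 12 | 2-acylcyclohexanone (C1, C5 diketone) | CC(C)(C)[Si](C)(C)O[C@H]1[C@H](C(=C)CO[Si](C)(C)C(C)(C)C)[C@@H](C(=O)[C@H](C)CCI)C(=O)[C@](C)(OC(C)(C)O2)[C@@H]12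
F7 | step 20 | 6-O-triethylsilyl ether of 29 | C=C1C(=O)O[C@H]2[C@H]1[C@@H](O[Si](CC)(CC)CC)[C@H](O)[C@H](C)CCC(=O)[C@](C)(O)[C@@H]2OC(=O)C(C)C
F8 | step 20 | 6-O-triethylsilyl-5-O-isovaleryl derivative | C=C1C(=O)O[C@H]2[C@H]1[C@@H](O[Si](CC)(CC)CC)[C@H](OC(=O)CC(C)C)[C@H](C)CCC(=O)[C@](C)(O)[C@@H]2OC(=O)C(C)C
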